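The route rests on cutting the bond between the side-chain CH2 and the olefinic ring carbon of the hydroxymethyl-bearing anhydride (ring A). The feature exploited is the CH2–CH pair that links ring A to the stereocentre. It is a vinyl group in disguise, and the stereocentre carries pentyl plus an sp2 carbon of ring B, for which boron can stand in. An enantioselective palladium-catalysed conjunctive cross-coupling of a pentyl(vinyl)boronate with a 3-bromofuran (masked ring A) forms the CH2–ring A bond, the pentyl–CH bond and the stereocentre in one operation. Ring B then enters as a second furan by a stereoretentive 1,2-shift, and both furans are oxidised to anhydrides.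

Key step: step 3

Assumption: both antipodes of the ferrocenyl bisphosphine are sold; the one that delivers the (R)-boronate 10 is used, with its sense of induction assigned by analogy with simpler alkyl(vinyl)boronates.
Assumption: the target is taken to be isolable in the drawn open form (free CH2OH beside an intact anhydride), so water is kept away once the hydroxyl group is free.

Step 1
Reactants: 1 3,4-dibromofuran; 2 (triisopropylsiloxy)methyl chloride
Product: 4 [(4-bromofuran-3-yl)methoxy]triisopropylsilane, via 3-bromo-4-lithiofuran 3 (not isolated)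
Conditions: n-BuLi (1.0 equiv), Et2O, −78 °C; then 2, −78 to −40 °C
Reagents that add atoms: none
Why: Bromine–lithium exchange at one of the two equivalent C–Br bonds is fast at −78 °C, where the 3-furyllithium does not isomerise, and alkylation of the organolithium by the α-chloro ether should deliver the hydroxymethyl carbon already silyl-protected.

Step 2
Reactants: 1 3,4-dibromofuran; 5 1-hexyne
Product: 6 3-bromo-4-(hex-1-yn-1-yl)furan
Conditions: PdCl2(PhCN)2 (3 mol %), P(t-Bu)3 (6 mol %), CuI (2 mol %), i-Pr2NH, 1,4-dioxane, rt; 1 in threefold excess, the surplus recovered by distillation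
Reagents that add atoms: none
Why: This is a Sonogashira coupling in which the excess of the symmetrical dibromide should hold the reaction at mono-alkynylation, and the small, base-inert alkyne serves as the mask of the 2-oxohexyl chain.

Step 3
Reactants: 7 vinylboronic acid pinacol ester; 8 n-pentylmagnesium bromide; 4 [(4-bromofuran-3-yl)methoxy]triisopropylsilane
Product: 10 (R)-triisopropyl({4-[2-(4,4,5,5-tetramethyl-1,3,2-dioxaborolan-2-yl)heptyl]furan-3-yl}methoxy)silane, via pentyl(vinyl)boronate complex 9 (not isolated)
Conditions: 7, 8, NaOTf (3 equiv), THF, 0 °C to rt; then 4, Pd(OAc)2 (3 mol %), single antipode of 1,1′-bis[bis(3,5-dimethylphenyl)phosphino]-2,2′-bis[α-(dimethylamino)benzyl]ferrocene (MandyPhos type, 3.6 mol %), THF–DMSO, 40–60 °C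
Reagents that add atoms: none
Why: The Grignard reagent adds to boron of 7 and NaOTf frees the four-coordinate boronate 9 and scavenges bromide; zerovalent palladium inserts into the C–Br bond of 4, the resulting divalent furylpalladium cation binds the vinyl group of 9, pentyl shifts anti from boron to the α-carbon while palladium bonds to the terminal CH2, and reductive elimination forms the CH2–furan C3 bond. The closest known reaction type is the enantioselective conjunctive cross-coupling of Grignard-derived vinylboron ate complexes with aryl and heteroaryl bromides. No ring is closed. The stereocentre is set in the metallate shift, where the chiral bisphosphine on palladium selects the face of the bound vinyl group, so control comes from the catalyst alone. The step needs chemoselectivity for the conjunctive path over direct Suzuki-type transfer of vinyl or pentyl, which the wide-bite-angle ligand and the halide-free cationic palladium should secure, and its regiochemistry is fixed because boron can hand pentyl only to its own α-carbon. Furan 4 carries no acidic or electrophilic group, the silyl ether is inert, and boron stays on the stereocentre as the handle for ring B.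

Step 4
Reactants: 6 3-bromo-4-(hex-1-yn-1-yl)furan; 10 (R)-boronic ester
Product: 13 (R)-{[4-(2-[4-(hex-1-yn-1-yl)furan-3-yl]heptyl)furan-3-yl]methoxy}triisopropylsilane, via furyllithium 11 (not isolated), via lithium furylboronate complex 12 (not isolated)
Conditions: 6 (1.1 equiv), n-BuLi, THF, −78 °C; 10, −78 °C; then NBS (1.1 equiv), THF, −78 °C
Reagents that add atoms: none
Why: This is the enantiospecific sp2–sp3 coupling of a secondary boronic ester with a lithiated electron-rich heteroarene, in which bromonium attack at C2 of the boron-bound furan triggers a stereoretentive 1,2-shift of the secondary alkyl group to C3 and loss of bromide and boron restores the furan, the anionic boronate being far more nucleophilic than the neutral ring A furan.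

Step 5
Reactants: 13 (R)-bis-furan
Product: 15 (R)-bis(5-hydroxyfuran-2(5H)-one) as a mixture of lactol regioisomers and epimers, via bis-endoperoxide 14 (not isolated)
Conditions: O2, hν (visible), tetraphenylporphyrin (cat.), i-Pr2NEt, CH2Cl2, −78 °C
Reagents that add atoms: oxygen, O=O
Why: A (4+2) addition of singlet oxygen across C2/C5 of each furan, followed by Kornblum–DeLaMare-type opening of the endoperoxides by the hindered base, should give the γ-hydroxybutenolides, whose isomerism is irrelevant because all converge in step 6, while alkyne, silyl ether and stereocentre stay untouched.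

Step 6
Reactants: 15 (R)-bis(5-hydroxyfuran-2(5H)-one)
Product: 16 (R)-3-(hex-1-yn-1-yl)-4-[1-(2,5-dioxo-4-{[(triisopropylsilyl)oxy]methyl}-2,5-dihydrofuran-3-yl)heptan-2-yl]furan-2,5-dione
Conditions: Dess–Martin periodinane (3 equiv), CH2Cl2, 0 °C to rt
Reagents that add atoms: none
Why: Dess–Martin oxidation of both lactols to cyclic anhydrides should funnel every isomer of 15 into one compound under non-basic conditions that leave the vinylogously acidic C–H of the stereocentre alone.

Step 7
Reactants: 16 (R)-alkynyl bis-anhydride
Product: 17 (R)-3-(2-oxohexyl)-4-[1-(2,5-dioxo-4-{[(triisopropylsilyl)oxy]methyl}-2,5-dihydrofuran-3-yl)heptan-2-yl]furan-2,5-dione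
Conditions: Ph3PAuNTf2 (5 mol %), H2O (5 equiv), 1,4-dioxane, 40 °C; then toluene azeotrope
Reagents that add atoms: water, O
Why: This is a gold-catalysed alkyne hydration in which, now that ring B is an anhydride, the alkyne is polarised as the terminus of a dienyne acceptor, so water should attack the butyl-bearing carbon and tautomerisation gives the 2-oxohexyl chain, while the neutral medium spares the silyl ether and azeotropic drying recloses any opened anhydride.

Step 8
Reactants: 17 (R)-silyl ether
Product: 18 (R)-3-{1-[4-(hydroxymethyl)-2,5-dioxo-2,5-dihydrofuran-3-yl]heptan-2-yl}-4-(2-oxohexyl)furan-2,5-dione (target)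
Conditions: HF·pyridine, THF, 0 °C to rt, polyethylene vessel; short cold acidic work-up
Reagents that add atoms: none
Why: Fluoride-mediated desilylation of the primary silyl ether runs under acidic, water-poor conditions, and attack of the freed hydroxyl on the intact anhydride would need an anti-Bredt bicyclo[2.2.1] intermediate, so translactonisation should be blocked as long as the ring stays closed.

Compound list
1 | 3,4-dibromofuran | Brc1cocc1Br | starting material
2 | (triisopropylsiloxy)methyl chloride | ClCO[Si](C(C)C)(C(C)C)C(C)C | starting material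
3 | 3-bromo-4-lithiofuran | [Li]c1cocc1Br | intermediate
4 | [(4-bromofuran-3-yl)methoxy]triisopropylsilane | Brc1cocc1CO[Si](C(C)C)(C(C)C)C(C)C | intermediate
5 | 1-hexyne | C#CCCCC | starting material
6 | 3-bromo-4-(hex-1-yn-1-yl)furan | CCCCC#Cc1cocc1Br | intermediate
7 | vinylboronic acid pinacol ester | C=CB1OC(C)(C)C(C)(C)O1 | starting material
8 | n-pentylmagnesium bromide | CCCCC[Mg]Br | starting material
9 | bromomagnesium pentyl(vinyl)(pinacolato)borate | CCCCC[B-]1(C=C)OC(C)(C)C(C)(C)O1.[Mg+]Br | intermediate
10 | (R)-triisopropyl({4-[2-(4,4,5,5-tetramethyl-1,3,2-dioxaborolan-2-yl)heptyl]furan-3-yl}methoxy)silane | CCCCC[C@H](Cc1cocc1CO[Si](C(C)C)(C(C)C)C(C)C)B1OC(C)(C)C(C)(C)O1 | intermediate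
11 | [4-(hex-1-yn-1-yl)furan-3-yl]lithium | [Li]c1cocc1C#CCCCC | intermediate
12 | lithium (R)-[4-(hex-1-yn-1-yl)furan-3-yl]boronate complex of 10 | CCCCC[C@H](Cc1cocc1CO[Si](C(C)C)(C(C)C)C(C)C)[B-]1(c2cocc2C#CCCCC)OC(C)(C)C(C)(C)O1.[Li+] | intermediate
13 | (R)-{[4-(2-[4-(hex-1-yn-1-yl)furan-3-yl]heptyl)furan-3-yl]methoxy}triisopropylsilane | CCCCC[C@H](Cc1cocc1CO[Si](C(C)C)(C(C)C)C(C)C)c1cocc1C#CCCCC | intermediate
14 | bis-endoperoxide of 13 (each furan as a 2,3,7-trioxabicyclo[2.2.1]hept-5-ene; (R) at heptyl C2, bridgeheads as a mixture) | CCCCC[C@H](CC1=C(CO[Si](C(C)C)(C(C)C)C(C)C)C2OOC1O2)C1=C(C#CCCCC)C2OOC1O2 | intermediate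
15 | (R)-bis(5-hydroxyfuran-2(5H)-one), mixture of lactol regioisomers and epimers (one regioisomer drawn) | CCCCC[C@H](CC1=C(CO[Si](C(C)C)(C(C)C)C(C)C)C(=O)OC1O)C1=C(C#CCCCC)C(=O)OC1O | intermediate
16 | (R)-3-(hex-1-yn-1-yl)-4-[1-(2,5-dioxo-4-{[(triisopropylsilyl)oxy]methyl}-2,5-dihydrofuran-3-yl)heptan-2-yl]furan-2,5-dione | CCCCC[C@H](CC1=C(CO[Si](C(C)C)(C(C)C)C(C)C)C(=O)OC1=O)C1=C(C#CCCCC)C(=O)OC1=O | intermediate
17 | (R)-3-(2-oxohexyl)-4-[1-(2,5-dioxo-4-{[(triisopropylsilyl)oxy]methyl}-2,5-dihydrofuran-3-yl)heptan-2-yl]furan-2,5-dione | CCCCC[C@H](CC1=C(CO[Si](C(C)C)(C(C)C)C(C)C)C(=O)OC1=O)C1=C(CC(=O)CCCC)C(=O)OC1=O | intermediate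
18 | (R)-3-{1-[4-(hydroxymethyl)-2,5-dioxo-2,5-dihydrofuran-3-yl]heptan-2-yl}-4-(2-oxohexyl)furan-2,5-dione | CCCCC[C@H](CC1=C(CO)C(=O)OC1=O)C1=C(CC(=O)CCCC)C(=O)OC1=O | target

Total step count: 8. Longest linear sequence: 7 steps (1, 3, 4, 5, 6, 7, 8).

Steps most likely to fail

Step 3. Oxidative addition of the electron-rich, ortho-substituted bromofuran may be slow, and residual halide may block the cationic palladium. Direct transfer of vinyl or pentyl, or loss of facial control, could then compete. The fallback sets out from 4 and returns at 10; it sets the stereocentre first and makes the same CH2–furan bond afterwards. 1-Heptene is diborated enantioselectively (B2pin2, Pt(dba)3, TADDOL-derived phenylphosphonite, THF, 60 °C) to (S)-1,2-bis(4,4,5,5-tetramethyl-1,3,2-dioxaborolan-2-yl)heptane F1. Only its primary, neighbour-activated C–B bond is then coupled with 4 in a Suzuki–Miyaura reaction (Pd(OAc)2, RuPhos, KOH, THF–H2O, 70 °C) to give 10.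

Step 4. Bromination of the free ring A furan, ipso-bromodeboronation, or a sluggish shift of the hindered secondary alkyl group may consume the boronate complex. The fallback sets out from 10 and 6 and returns at 13; it replaces the electrophile-triggered shift by a metal-catalysed coupling. Boronate 10 is activated with t-BuLi (THF, −78 °C) to the lithium (R)-tert-butylboronate complex F2. This is transmetallated with retention by ZnCl2 to the (R)-secondary alkylzinc chloride F3, which is joined to 6 in a stereoretentive Negishi coupling (Pd(OAc)2, CPhos, THF, rt).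

Step 7. The electron-poor alkyne may be activated only slowly, so that hydrolytic opening of the anhydrides and premature loss of the silyl group overtake hydration. The fallback sets out from 13 and returns at 17; it places the oxygen while ring B is still a furan. Copper-catalysed borylcupration–protonation (B2pin2, CuCl, Xantphos, NaOt-Bu, MeOH, THF, rt) puts copper next to the furan and boron on the butyl-bearing carbon, giving the (R,Z)-alkenylboronate F4. Oxidation with NaBO3 in THF–H2O gives the (R)-keto bis-furan F5. The conditions of step 5 lead through the keto bis-endoperoxide F6 to the keto bis-lactol F7, and the conditions of step 6 give 17.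

Further compounds
F1 | step 3 | (S)-1,2-bis(4,4,5,5-tetramethyl-1,3,2-dioxaborolan-2-yl)heptane | CCCCC[C@H](CB1OC(C)(C)C(C)(C)O1)B1OC(C)(C)C(C)(C)O1
F2 | step 4 | lithium (R)-tert-butylboronate complex of 10 | CCCCC[C@H](Cc1cocc1CO[Si](C(C)C)(C(C)C)C(C)C)[B-]1(C(C)(C)C)OC(C)(C)C(C)(C)O1.[Li+]
F3 | step 4 | (R)-[1-(4-{[(triisopropylsilyl)oxy]methyl}furan-3-yl)heptan-2-yl]zinc chloride | CCCCC[C@H](Cc1cocc1CO[Si](C(C)C)(C(C)C)C(C)C)[Zn]Cl
F4 | step 7 | (R,Z)-alkenylboronate: 13 with the alkyne converted to furyl-CH=C(Bpin)-butyl | CCCCC[C@H](Cc1cocc1CO[Si](C(C)C)(C(C)C)C(C)C)c1cocc1/C=C(\CCCC)B1OC(C)(C)C(C)(C)O1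
F5 | step 7 | (R)-1-{4-[1-(4-{[(triisopropylsilyl)oxy]methyl}furan-3-yl)heptan-2-yl]furan-3-yl}hexan-2-one | CCCCC[C@H](Cc1cocc1CO[Si](C(C)C)(C(C)C)C(C)C)c1cocc1CC(=O)CCCC
F6 | step 7 | bis-endoperoxide of F5 ((R) at heptyl C2, bridgeheads as a mixture) | CCCCC[C@H](CC1=C(CO[Si](C(C)C)(C(C)C)C(C)C)C2OOC1O2)C1=C(CC(=O)CCCC)C2OOC1O2
F7 | step 7 | (R)-keto bis(5-hydroxyfuran-2(5H)-one), mixture of lactol isomers (one regioisomer drawn) | CCCCC[C@H](CC1=C(CO[Si](C(C)C)(C(C)C)C(C)C)C(=O)OC1O)C1=C(CC(=O)CCCC)C(=O)OC1O
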